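## Structural features

The target 20 is a (2S)-flavanone. Aromatic ring A is fused to a dihydropyranone ring C (O1, C2, C3, C4=O, C4a, C8a); C2 carries a 4-hydroxy-2-methoxyphenyl ring B, C5 and C7 carry free hydroxyls, and C8 carries a ten-carbon chain CH2–CH(isopropenyl)–CH2CH2–C(OH)Me2, a lavandulyl group hydrated at its trisubstituted alkene. There are two stereocentres, C2 (S) and the chain carbon C2'' (R). They lie six bonds apart, so neither can steer the other and each needs its own source of asymmetry. C2 is fragile: a 5,7-dihydroxyflavanone opens under base to the 2'-hydroxychalcone and recloses without memory, and the electron-rich ring B also eases ionisation of the C2–O1 bond. The isopropenyl group forbids hydrogenation and, under acid, adds the neighbouring C7 or C8a hydroxyl to give a chroman; the tertiary alcohol is acid-sensitive as well. The real difficulties are regiochemical and chemoselective rather than skeletal: the chain must sit on C8 and not C6 of a phloroglucinol nucleus, only one of the two alkenes of the terpene unit may be hydrated, and C2 must be set late under conditions that are neither basic nor acidic. The chain centre corresponds to (S)-lavandulol; its label becomes R only because the CIP order changes once the carbinol carbon is bonded to ring A. The key step exploits the fact that C4 is a single carbon between C4a and C3, while C2–C3 with ring B is the two-carbon unit of an arylacetylene: an ortho-iodophenol (iodine on C4a, hydroxyl on C8a), carbon monoxide and the alkyne give ring C at the flavone level, where C2 is trigonal and no stereocentre can be lost.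

## Logic of the disconnections

20 ⇒ 19. The three aryl O–Si bonds are cut. Free phenols would not survive the organozinc, hydride and copper hydride chemistry upstream, and one kind of silyl ether allows a single unmasking. The demand on the forward step is a near-neutral fluoride source, so that C2 and the isopropenyl group are not touched.

19 ⇒ 18. The C2–H bond (with C3–H) is cut, which turns the stereocentre into the trigonal C2 of a flavone. This removes the only configurationally labile centre from every earlier step. The forward step must add hydride to one face of C2=C3 under catalyst control and leave the isopropenyl group and the C4 carbonyl alone.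

18 ⇒ 12 + 15 + 16 (through 17). The bonds C4a–C4, C4–C3 and O1–C2 are cut. C4 is a one-carbon unit and C2–C3 with ring B is an alkyne, so ring C falls apart into three simple pieces and the synthesis becomes convergent. The forward step needs iodine ortho to the only free hydroxyl, carbonylation faster than direct alkynylation, and 6-endo rather than 5-exo closure.

12 ⇒ 11. The C4a–I bond is cut. The free C8a hydroxyl is the natural director for the halogen, and 11 has only one open position ortho to it. The forward step must iodinate that carbon and not the CH between the two silyloxy groups, and must be faster on the arene than on the isopropenyl group.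

11 ⇒ 10 ⇒ 9. The C–H bond next to the carbinol carbon and the O–acyl bond are cut first, then the two C–O bonds of the oxirane. The tertiary alcohol is the Markovnikov hydrate of the trisubstituted alkene, so the chain returns to an unmodified lavandulyl group. The forward steps need a peracid that selects the more substituted alkene and a hydride that attacks the less substituted oxirane carbon; the same hydride removes the acetate.

9 ⇒ 7 + 3 (through 8). The C8–C1'' bond is cut, the only C–C bond between ring A and the chain. This splits the molecule into a phloroglucinol piece and a terpene piece. The forward step asks an alkylzinc with a β stereocentre and an allylic β hydrogen to couple at a doubly ortho-substituted aryl iodide without β-hydride elimination.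

7 ⇒ 6 ⇒ 5 ⇒ 4. The O–acyl bond, the C–I bond and two O–Si bonds are cut in turn, leading to a cheap symmetric triol. The oxygen left unsilylated in 5 is the future O1, so the three ring oxygens are differentiated at the first step. The forward steps need a partial silylation and an iodination ortho rather than para to the hydroxyl.

3 ⇒ 2 ⇒ 1. The C–I bond is cut, and then the two enantiomers are separated. The chain stereocentre is bought as a racemate, so the forward step needs an enzyme that distinguishes a stereocentre one carbon removed from the hydroxyl.

15 ⇒ 14 ⇒ 13. The terminal alkyne carbon and the O–Si bond are cut, leading to a commercial hydroxy aldehyde. The one-carbon homologation must not use conditions that strip a silyl group para to a formyl group.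

## Other disconnections considered

Alternative 1: Ring A is made last by cutting its C4a–C5 bond, with ring C and C2 already present as a 2-aryl-2,3-dihydropyran-4-one. The forward key step heats the dioxinone A2 (the dihydropyranone with a dioxinone and the terpene chain on the carbon that becomes C8). Acetone is lost by retro-[4+2] reaction, the C7 ketone of the acylketene enolises towards C8, and the dienylketene closes by 6π-electrocyclisation between C4a and the ketene carbon. Tautomerisation would give A1 with both ring A hydroxyls free.
- In its favour: the position of the chain is fixed by construction, so there is no 6- versus 8-alkyl question. The two phenols need no protection or differentiation. No metal is used. C2 would be set early by a well-established catalytic asymmetric hetero-Diels–Alder reaction of the ring B aldehyde.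
- Against it here: A2 combines a β-keto-dioxinone, a vinylogous ester and a disposable stereocentre, and its assembly would take more steps than the whole of ring A costs in the chosen plan, where ring A is bought. The acylketene can also be captured at oxygen. The thermolysis exposes a C2 benzylic ether with an electron-rich aryl group, and then a free 5,7-dihydroxyflavanone, to prolonged heat.
- Comparison: on regiocontrol of ring A and on the number of protecting groups this route is the equal or the better of the chosen plan, and it avoids a late asymmetric reduction. On step economy and on thermal stress at C2 it is the weaker.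

Alternative 2: The bonds C8a–C8 and C6–C7 of ring A are cut. The forward key step heats the cyclobutenone A5 with the siloxyalkyne A4. Electrocyclic opening to a vinylketene, [2+2] addition to the ynol ether, 4π opening and 6π closure would give the phenol A3, free only at the future C8a, with a silyl ether at C7 and a 4-methoxybenzyl ether at C5.
- In its favour: all three ring oxygens come out differentiated with no statistical silylation and no ortho-versus-para iodination question. The chain stereocentre comes from (R)-limonene of the chiral pool (ring cleavage gives the ester from which A4 is made by ester-to-ynolate homologation), so no resolution is needed.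
- Against it here: A4 and A5 each need several steps. A3 is only the counterpart of 11 in the chosen plan, so ring C must still be built afterwards. The 4-methoxybenzyl ether must later be removed from a phloroglucinol ring that tolerates neither oxidants such as DDQ nor strong acid.
- Comparison: on certainty of oxygen differentiation and on the source of chirality this route is better than the chosen plan. On mechanism it is a reliable thermal cascade. On step economy it is clearly longer, because it synthesises a ring that phloroglucinol supplies.

Alternative 3: The bonds O1–C2 and C3–C4 of ring C are cut. The forward key step treats the salicylaldehyde dimethyl acetal A7 with a chiral phosphoric acid. Loss of methanol would give a 4-methoxy ortho-quinone methide, which adds the styrene A8 in an inverse-demand [4+2] reaction to give the 2,4-cis flavan A6. C2 is set together with a C4 centre that is later oxidised away.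
- In its favour: ring C is closed and C2 set in one catalytic operation, without carbon monoxide, palladium or a late reduction, and C2 is never formed under basic conditions.
- Against it here: the acid meets an isopropenyl group beside an electron-rich ring, a styrene that is a para-hydroxystyrene and prone to oligomerisation, and a product whose C2–O1 bond is easily ionised, so the selectivity could erode in the flask. The quinone methide is fully substituted and crowded by the C5 silyloxy group. Taking the C4 methoxy group to the ketone costs further steps on a sensitive benzylic ether.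
- Comparison: in joining ring formation and stereocontrol in one step this route is better than the chosen plan, and it is about equal in step count after the ring A phenol. It is weaker in compatibility with the acid-sensitive chain and in precedent for so hindered a quinone methide.

Key step: step 12

Remark 1: the chain stereocentre of the target corresponds to (S)-lavandulol, so the racemic alcohol is resolved first.

Remark 2: the bisphosphine in step 13 is written as the S hand on the assumption that it delivers hydride to the face giving 2S; the sense is to be checked on a simple flavone and the R ligand used if required.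

Remark 3: within the same disconnection the iodophenol is redesigned. Both ring A ethers are triisopropylsilyl ethers and the tertiary alcohol stays free, so the free phenol is differentiated from the first step, and neither a selective silylation of an iodoresorcinol nor a separate protection of the alcohol is needed. The alkyne is made by Colvin homologation, because carbonate in methanol would strip a silyl group para to a formyl group.

## Route

Step 1
Reactants: 1 (±)-lavandulol [rac-5-methyl-2-(prop-1-en-2-yl)hex-4-en-1-ol]
Product: 2 (S)-lavandulol [(2S)-5-methyl-2-(prop-1-en-2-yl)hex-4-en-1-ol]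
Conditions: immobilised Candida antarctica lipase B, vinyl acetate, hexane, 25 °C, stopped beyond half conversion; chromatography from the acetate
Reagents that add atoms: none
Why: Lipase-catalysed kinetic resolution by irreversible transesterification, a known way to resolve this primary alcohol; the enzyme should acylate the R alcohol faster, so the slow-reacting S alcohol is recovered and its optical purity rises as conversion passes one half. No stereocentre is created; the chain stereocentre of the target is fixed here.

Step 2
Reactants: 2 (S)-lavandulol
Product: 3 (3S)-3-(iodomethyl)-2,6-dimethylhepta-1,5-diene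
Conditions: I2, PPh3, imidazole, CH2Cl2, 0 °C → 25 °C
Reagents that add atoms: iodine, II
Why: Appel-type iodination is an SN2 displacement at the primary carbon, so the adjacent stereocentre and both alkenes are untouched and the label stays S.

Step 3
Reactants: 4 phloroglucinol
Product: 5 3,5-bis(triisopropylsilyloxy)phenol
Conditions: i-Pr3SiCl (2.0 equiv), imidazole, DMF, 0 °C → 25 °C; chromatography
Reagents that add atoms: chlorotriisopropylsilane, CC(C)[Si](Cl)(C(C)C)C(C)C
Why: Silylation of phenols with a bulky chlorosilane; with two equivalents the bis-ether is the statistically favoured product of a cheap triol, and the mono- and tris-ethers are separable and recyclable. The oxygen left free is the future O1.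

Step 4
Reactants: 5 3,5-bis(triisopropylsilyloxy)phenol
Product: 6 2-iodo-3,5-bis(triisopropylsilyloxy)phenol
Conditions: N-iodosuccinimide (1.0 equiv), CH2Cl2, −40 → 0 °C, dark
Reagents that add atoms: N-iodosuccinimide, O=C1CCC(=O)N1I
Why: Electrophilic aromatic iodination of a free phenol; the CH para to the hydroxyl lies between two triisopropylsilyloxy groups and is sterically closed, so iodine should enter ortho to the hydroxyl.

Step 5
Reactants: 6 2-iodo-3,5-bis(triisopropylsilyloxy)phenol
Product: 7 2-iodo-3,5-bis(triisopropylsilyloxy)phenyl acetate
Conditions: Ac2O, pyridine, DMAP (cat.), CH2Cl2, 0 → 25 °C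
Reagents that add atoms: acetic anhydride, CC(=O)OC(C)=O
Why: Standard O-acetylation; the acetate removes the acidic proton that would quench the alkylzinc reagent, tempers the ring for the peracid step, and is lost without a step of its own in step 8.

Step 6
Reactants: 3 (3S)-3-(iodomethyl)-2,6-dimethylhepta-1,5-diene; 7 2-iodo-3,5-bis(triisopropylsilyloxy)phenyl acetate
Product: 9 2-[(2R)-5-methyl-2-(prop-1-en-2-yl)hex-4-en-1-yl]-3,5-bis(triisopropylsilyloxy)phenyl acetate, via alkylzinc iodide 8 (not isolated)
Conditions: Zn dust (activated with BrCH2CH2Br, Me3SiCl), LiCl, THF, 40 °C; then 7, Pd(OAc)2 (3 mol %), SPhos (6 mol %), THF, 25 → 45 °C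
Reagents that add atoms: none
Why: Negishi cross-coupling: zinc inserts into the primary C–I bond of 3, and the β-branched alkylzinc iodide 8 transmetalates to the arylpalladium species formed from 7. A bulky biarylphosphine speeds reductive elimination over β-hydride elimination, so the β stereocentre should be carried through unchanged (it is labelled R only because the CIP order changes); esters, silyl ethers and isolated alkenes tolerate organozinc halides.

Step 7
Reactants: 9 2-[(2R)-5-methyl-2-(prop-1-en-2-yl)hex-4-en-1-yl]-3,5-bis(triisopropylsilyloxy)phenyl acetate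
Product: 10 2-[(2S)-3-(3,3-dimethyloxiran-2-yl)-2-(prop-1-en-2-yl)propyl]-3,5-bis(triisopropylsilyloxy)phenyl acetate (both epimers at the oxirane CH)
Conditions: mCPBA (1.05 equiv), NaHCO3, CH2Cl2, −20 → 0 °C
Reagents that add atoms: 3-chloroperoxybenzoic acid, O=C(OO)c1cccc(Cl)c1
Why: Prilezhaev epoxidation; the trisubstituted alkene is markedly more nucleophilic than the 1,1-disubstituted isopropenyl group, so one equivalent of peracid at low temperature should select it, and the acetylated ring is not oxidised. The new oxirane CH becomes CH2 in step 8, so its configuration is irrelevant (the chain label reads S only because the oxirane changes the CIP order).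

Step 8
Reactants: 10 2-[(2S)-3-(3,3-dimethyloxiran-2-yl)-2-(prop-1-en-2-yl)propyl]-3,5-bis(triisopropylsilyloxy)phenyl acetate
Product: 11 2-[(2R)-5-hydroxy-5-methyl-2-(prop-1-en-2-yl)hexyl]-3,5-bis(triisopropylsilyloxy)phenol
Conditions: LiBHEt3 (4 equiv), THF, 0 → 25 °C; aq NH4Cl
Reagents that add atoms: none
Why: LiBHEt3 opens trisubstituted epoxides by SN2 attack of hydride at the less substituted carbon, giving the tertiary alcohol, and in the same operation reduces the aryl acetate to the free phenol; aryl triisopropylsilyl ethers and alkenes are inert to it.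

Step 9
Reactants: 11 2-[(2R)-5-hydroxy-5-methyl-2-(prop-1-en-2-yl)hexyl]-3,5-bis(triisopropylsilyloxy)phenol
Product: 12 2-[(2R)-5-hydroxy-5-methyl-2-(prop-1-en-2-yl)hexyl]-6-iodo-3,5-bis(triisopropylsilyloxy)phenol
Conditions: N-iodosuccinimide (1.0 equiv), CH2Cl2, −60 → −20 °C, dark; aq Na2S2O3
Reagents that add atoms: N-iodosuccinimide, O=C1CCC(=O)N1I
Why: Electrophilic iodination ortho to the only free phenol: the remaining ortho carbon is the sole unhindered hydroxyl-activated position, the other CH being flanked by two triisopropylsilyloxy groups. The highly activated ring should react at low temperature far faster than the isopropenyl group can enter iodoetherification.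

Step 10
Reactants: 13 4-hydroxy-2-methoxybenzaldehyde
Product: 14 2-methoxy-4-(triisopropylsilyloxy)benzaldehyde
Conditions: i-Pr3SiCl, imidazole, DMF, 25 °C
Reagents that add atoms: chlorotriisopropylsilane, CC(C)[Si](Cl)(C(C)C)C(C)C
Why: Routine silylation of a phenol; the triisopropylsilyl ether withstands diethylamine in step 12 and leaves with the other two in step 14.

Step 11
Reactants: 14 2-methoxy-4-(triisopropylsilyloxy)benzaldehyde
Product: 15 1-ethynyl-2-methoxy-4-(triisopropylsilyloxy)benzene
Conditions: Me3SiCHN2, n-BuLi, THF, −78 °C → 25 °C
Reagents that add atoms: trimethylsilyldiazomethane, C[Si](C)(C)C=[N+]=[N-]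
Why: Colvin homologation: lithiated trimethylsilyldiazomethane adds to the aldehyde, Peterson elimination gives a diazoalkene, and loss of nitrogen with 1,2-shift delivers the terminal alkyne. The aprotic low-temperature conditions leave the aryl silyl ether intact.

Step 12
Reactants: 12 2-[(2R)-5-hydroxy-5-methyl-2-(prop-1-en-2-yl)hexyl]-6-iodo-3,5-bis(triisopropylsilyloxy)phenol; 15 1-ethynyl-2-methoxy-4-(triisopropylsilyloxy)benzene; 16 carbon monoxide
Product: 18 8-[(2R)-5-hydroxy-5-methyl-2-(prop-1-en-2-yl)hexyl]-2-[2-methoxy-4-(triisopropylsilyloxy)phenyl]-5,7-bis(triisopropylsilyloxy)-4H-chromen-4-one, via ynone 17 (not isolated)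
Conditions: PdCl2(PPh3)2 (5 mol %), CO (5 atm), Et2NH, 60 °C
Reagents that add atoms: none
Why: Zerovalent palladium, formed in the flask from PdCl2(PPh3)2 and the amine, inserts into the C4a–I bond of 12, and carbon monoxide 16 then inserts to give an aroyl complex of divalent palladium; the electron-rich, doubly ortho-substituted aryl group makes this migration fast, which together with the absence of copper disfavours direct alkynylation. Diethylamine deprotonates the palladium-bound alkyne 15, and reductive elimination forms C4–C3 and releases the ortho-hydroxyaryl ynone 17. The closest known reaction type is the palladium-catalysed carbonylative annulation of ortho-iodophenols with terminal alkynes to flavones, a carbonylative Sonogashira coupling followed by oxa-Michael cyclisation. Ring C closes by 6-endo-dig attack of the C8a hydroxyl on C2 of the ynone; the secondary amine first adds reversibly to C2 to give an enaminone, and addition–elimination at that carbon leads to the pyranone and not to the 5-exo aurone. No stereocentre is created, and the chain centre is remote from every reacting atom. The regiochemical demand is that the pyranone oxygen be the one flanked by the alkyl group; 12 meets it because its only free phenol is ortho to iodine on one side and to the chain on the other while both other ring oxygens are silylated, so the 6-alkyl isomer cannot form. Chemoselectivity rests on the aryl triisopropylsilyl ethers and the tertiary alcohol being inert to diethylamine and to the aroyl complex, and on the isolated alkene being a poor partner for it.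

Step 13
Reactants: 18 8-[(2R)-5-hydroxy-5-methyl-2-(prop-1-en-2-yl)hexyl]-2-[2-methoxy-4-(triisopropylsilyloxy)phenyl]-5,7-bis(triisopropylsilyloxy)-4H-chromen-4-one
Product: 19 (2S)-8-[(2R)-5-hydroxy-5-methyl-2-(prop-1-en-2-yl)hexyl]-2-[2-methoxy-4-(triisopropylsilyloxy)phenyl]-5,7-bis(triisopropylsilyloxy)-2,3-dihydro-4H-chromen-4-one
Conditions: Cu(OAc)2 (5 mol %), (S)-DTBM-SEGPHOS (5.5 mol %), (EtO)2MeSiH (3 equiv), t-BuOH (3 equiv), toluene, 0 → 25 °C; aq NH4F work-up
Reagents that add atoms: none
Why: Copper hydride-catalysed asymmetric conjugate reduction, known for 4H-chromen-4-ones: the ligated copper hydride adds hydride to C2 from the enantioface selected by the chiral bisphosphine, and tert-butanol protonates the copper enolate at C3. C2 is set by the catalyst alone (2S with the ligand hand of Remark 2), the chain stereocentre being too far away to interfere. The unactivated isopropenyl group and the electron-rich, peri-shielded C4 carbonyl should not be reduced at this temperature.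

Step 14
Reactants: 19 (2S)-8-[(2R)-5-hydroxy-5-methyl-2-(prop-1-en-2-yl)hexyl]-2-[2-methoxy-4-(triisopropylsilyloxy)phenyl]-5,7-bis(triisopropylsilyloxy)-2,3-dihydro-4H-chromen-4-one
Product: 20 (2S)-5,7-dihydroxy-8-[(2R)-5-hydroxy-5-methyl-2-(prop-1-en-2-yl)hexyl]-2-(4-hydroxy-2-methoxyphenyl)-2,3-dihydro-4H-chromen-4-one (target)
Conditions: TBAF/AcOH (1:1, 5 equiv), THF, 0 → 25 °C
Reagents that add atoms: none
Why: Fluoride cleavage of the three aryl silyl ethers; acetic acid keeps the medium near neutral, so the phenoxides are protonated as they form. Neither base-induced opening of ring C to the chalcone nor acid-induced cyclisation of the isopropenyl group onto a ring A hydroxyl should occur, so C2 and the chain are preserved.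

## Compound list

1 | (±)-lavandulol, rac-5-methyl-2-(prop-1-en-2-yl)hex-4-en-1-ol | CC(C)=CCC(CO)C(C)=C | starting material
2 | (S)-lavandulol, (2S)-5-methyl-2-(prop-1-en-2-yl)hex-4-en-1-ol | C=C(C)[C@H](CC=C(C)C)CO | intermediate
3 | (3S)-3-(iodomethyl)-2,6-dimethylhepta-1,5-diene | C=C(C)[C@H](CC=C(C)C)CI | intermediate
4 | phloroglucinol | Oc1cc(O)cc(O)c1 | starting material
5 | 3,5-bis(triisopropylsilyloxy)phenol | Oc1cc(O[Si](C(C)C)(C(C)C)C(C)C)cc(O[Si](C(C)C)(C(C)C)C(C)C)c1 | intermediate
6 | 2-iodo-3,5-bis(triisopropylsilyloxy)phenol | Oc1cc(O[Si](C(C)C)(C(C)C)C(C)C)cc(O[Si](C(C)C)(C(C)C)C(C)C)c1I | intermediate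
7 | 2-iodo-3,5-bis(triisopropylsilyloxy)phenyl acetate | CC(=O)Oc1cc(O[Si](C(C)C)(C(C)C)C(C)C)cc(O[Si](C(C)C)(C(C)C)C(C)C)c1I | intermediate
8 | [(2S)-5-methyl-2-(prop-1-en-2-yl)hex-4-en-1-yl]zinc iodide | C=C(C)[C@H](CC=C(C)C)C[Zn]I | intermediate
9 | 2-[(2R)-5-methyl-2-(prop-1-en-2-yl)hex-4-en-1-yl]-3,5-bis(triisopropylsilyloxy)phenyl acetate | C=C(C)[C@H](CC=C(C)C)Cc1c(OC(C)=O)cc(O[Si](C(C)C)(C(C)C)C(C)C)cc1O[Si](C(C)C)(C(C)C)C(C)C | intermediate
10 | 2-[(2S)-3-(3,3-dimethyloxiran-2-yl)-2-(prop-1-en-2-yl)propyl]-3,5-bis(triisopropylsilyloxy)phenyl acetate, both epimers at the oxirane CH | C=C(C)[C@H](CC1OC1(C)C)Cc1c(OC(C)=O)cc(O[Si](C(C)C)(C(C)C)C(C)C)cc1O[Si](C(C)C)(C(C)C)C(C)C | intermediate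
11 | 2-[(2R)-5-hydroxy-5-methyl-2-(prop-1-en-2-yl)hexyl]-3,5-bis(triisopropylsilyloxy)phenol | C=C(C)[C@H](CCC(C)(C)O)Cc1c(O)cc(O[Si](C(C)C)(C(C)C)C(C)C)cc1O[Si](C(C)C)(C(C)C)C(C)C | intermediate
12 | 2-[(2R)-5-hydroxy-5-methyl-2-(prop-1-en-2-yl)hexyl]-6-iodo-3,5-bis(triisopropylsilyloxy)phenol | C=C(C)[C@H](CCC(C)(C)O)Cc1c(O[Si](C(C)C)(C(C)C)C(C)C)cc(O[Si](C(C)C)(C(C)C)C(C)C)c(I)c1O | intermediate
13 | 4-hydroxy-2-methoxybenzaldehyde | COc1cc(O)ccc1C=O | starting material
14 | 2-methoxy-4-(triisopropylsilyloxy)benzaldehyde | COc1cc(O[Si](C(C)C)(C(C)C)C(C)C)ccc1C=O | intermediate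
15 | 1-ethynyl-2-methoxy-4-(triisopropylsilyloxy)benzene | C#Cc1ccc(O[Si](C(C)C)(C(C)C)C(C)C)cc1OC | intermediate
16 | carbon monoxide | [C-]#[O+] | starting material
17 | 1-{2-hydroxy-3-[(2R)-5-hydroxy-5-methyl-2-(prop-1-en-2-yl)hexyl]-4,6-bis(triisopropylsilyloxy)phenyl}-3-[2-methoxy-4-(triisopropylsilyloxy)phenyl]prop-2-yn-1-one | C=C(C)[C@H](CCC(C)(C)O)Cc1c(O[Si](C(C)C)(C(C)C)C(C)C)cc(O[Si](C(C)C)(C(C)C)C(C)C)c(C(=O)C#Cc2ccc(O[Si](C(C)C)(C(C)C)C(C)C)cc2OC)c1O | intermediate
18 | 8-[(2R)-5-hydroxy-5-methyl-2-(prop-1-en-2-yl)hexyl]-2-[2-methoxy-4-(triisopropylsilyloxy)phenyl]-5,7-bis(triisopropylsilyloxy)-4H-chromen-4-one | C=C(C)[C@H](CCC(C)(C)O)Cc1c(O[Si](C(C)C)(C(C)C)C(C)C)cc(O[Si](C(C)C)(C(C)C)C(C)C)c2c1OC(c1ccc(O[Si](C(C)C)(C(C)C)C(C)C)cc1OC)=CC2=O | intermediate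
19 | (2S)-8-[(2R)-5-hydroxy-5-methyl-2-(prop-1-en-2-yl)hexyl]-2-[2-methoxy-4-(triisopropylsilyloxy)phenyl]-5,7-bis(triisopropylsilyloxy)-2,3-dihydro-4H-chromen-4-one | C=C(C)[C@H](CCC(C)(C)O)Cc1c(O[Si](C(C)C)(C(C)C)C(C)C)cc(O[Si](C(C)C)(C(C)C)C(C)C)c2c1O[C@H](c1ccc(O[Si](C(C)C)(C(C)C)C(C)C)cc1OC)CC2=O | intermediate
20 | (2S)-5,7-dihydroxy-8-[(2R)-5-hydroxy-5-methyl-2-(prop-1-en-2-yl)hexyl]-2-(4-hydroxy-2-methoxyphenyl)-2,3-dihydro-4H-chromen-4-one | C=C(C)[C@H](CCC(C)(C)O)Cc1c(O)cc(O)c2c1O[C@H](c1ccc(O)cc1OC)CC2=O | target

## Count and risk

Total: 14 steps. Longest linear sequence: 10 steps (4 → 5 → 6 → 7 → 9 → 10 → 11 → 12 → 18 → 19 → 20; steps 3–9 and 12–14). The terpene branch (steps 1, 2) and the alkyne branch (steps 10, 11) join at steps 6 and 12.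

Step 12 (key step). Most likely to go wrong is loss of the carbonylative pathway. Oxidative addition into a very electron-rich, doubly ortho-substituted C–I bond is slow, and the crowded aroyl complex may be intercepted by diethylamine (amide formation), or the arylpalladium species may couple the alkyne before carbon monoxide inserts and then close to a benzofuran. Premature loss of the C5 silyl group at the ynone stage would also reopen the 6- versus 8-alkyl question. Fallback, setting out from 12 and 15 and returning at 17 and hence 18: 15 is deprotonated (n-BuLi, THF, −78 °C) and acylated with N-methoxy-N-methylcarbamoyl chloride to give the Weinreb amide N-methoxy-3-[2-methoxy-4-(triisopropylsilyloxy)phenyl]-N-methylprop-2-ynamide F1. 12 is deprotonated at both hydroxyls with MeMgCl and submitted to iodine–magnesium exchange with i-PrMgCl·LiCl to give the arylmagnesium chloride bis(chloromagnesium alkoxide) F2, which is acylated by F1 to give 17 after work-up. Diethylamine in ethanol then closes 17 to 18 by the same 6-endo addition–elimination, with no palladium and no carbon monoxide.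

Step 13. Most likely is sluggish or weakly face-selective hydride transfer, because the chromenone is a deactivated vinylogous ester with an ortho-substituted aryl group on C2 and a crowded ring A. Further reduction of the liberated ketone, or β-elimination of the copper enolate with opening of ring C, would also lower the yield or the purity at C2. Fallback, setting out from 18 and returning at 19: non-selective conjugate reduction with an achiral copper hydride (Cu(OAc)2, 1,2-bis(diphenylphosphino)benzene, (EtO)2MeSiH, t-BuOH) gives the C2-epimeric flavanone F3. Asymmetric transfer hydrogenation (RuCl(p-cymene)[TsDPEN], in the hand that consumes the 2R epimer, HCO2H/Et3N) then resolves it kinetically: the 2R epimer is reduced to the cis-flavan-4-ol F4, and unreacted 19 is separated by chromatography.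

Step 6. Most likely is β-hydride elimination from the alkylpalladium intermediate, whose β hydrogen is allylic, in competition with a slow reductive elimination at the hindered arene. This would give a diene and reduced arene, and reinsertion could erode the β stereocentre. Fallback, setting out from 3 and 7 and returning at 9: 3 undergoes iodine–lithium exchange (t-BuLi, Et2O, −78 °C) and is trapped with B-methoxy-9-borabicyclo[3.3.1]nonane to give the lithium borinate F5, which is coupled with 7 in a B-alkyl Suzuki–Miyaura reaction (PdCl2(dppf), K3PO4, DMF). If the base removes the acetate, the phenol F6 so formed, 2-[(2R)-5-methyl-2-(prop-1-en-2-yl)hex-4-en-1-yl]-3,5-bis(triisopropylsilyloxy)phenol, is re-acetylated (Ac2O, pyridine) to 9.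

Step 9. Most likely is iodine entering at the wrong place: at the CH between the two silyloxy groups, or at the isopropenyl group with capture of the iodonium ion by the phenol or the tertiary alcohol (iodoetherification). Fallback, setting out from 6 (with 8) and returning at 12, in which both ortho iodines are placed before any alkene is present: 6 is iodinated once more to 2,6-diiodo-3,5-bis(triisopropylsilyloxy)phenol F7 and acetylated to its acetate F8. F8, used in excess and recovered, is coupled once with 8 under the conditions of step 6 to give the iodo acetate F9. Buffered mCPBA gives the oxirane F10, and LiBHEt3 opens the oxirane and removes the acetate to give 12.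

Step 4. Most likely is iodination para to the hydroxyl, or twofold iodination, if the steric bias of the two silyloxy groups is smaller than expected. Fallback, setting out from 4 and returning at 6, with the order inverted so that symmetry fixes the position of iodine: 4 is mono-iodinated (I2, NaHCO3, aqueous THF, 0 °C) to 2-iodobenzene-1,3,5-triol F11. Two equivalents of i-Pr3SiCl with imidazole then silylate the unhindered hydroxyl para to iodine and one of the two equivalent ortho hydroxyls, giving 6.

Step 1. Most likely is insufficient discrimination by the lipase, because the stereocentre is one carbon removed from the reacting hydroxyl; the alcohol would then be recovered with too low an optical purity or only at high conversion. Fallback, which replaces 1 as the source of the stereocentre, sets out from commercial (S)-4-benzyl-1,3-oxazolidin-2-one rather than from a numbered compound, and returns at 2: N-acylation with 3-methylbut-2-enoyl chloride (n-BuLi, THF, −78 °C) gives the imide F12. Deconjugative α-alkylation of its dienolate (NaN(SiMe3)2, THF, −78 °C, prenyl bromide) should, by the usual chelated enolate model, give the (2S)-imide F13. LiBH4 (Et2O, MeOH, 0 °C) releases 2 and the auxiliary.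

## Further compounds

F1 | step 12 | N-methoxy-3-[2-methoxy-4-(triisopropylsilyloxy)phenyl]-N-methylprop-2-ynamide | CON(C)C(=O)C#Cc1ccc(O[Si](C(C)C)(C(C)C)C(C)C)cc1OC
F2 | step 12 | arylmagnesium chloride from 12, with both hydroxyls as chloromagnesium alkoxides | C=C(C)[C@H](CCC(C)(C)O[Mg]Cl)Cc1c(O[Si](C(C)C)(C(C)C)C(C)C)cc(O[Si](C(C)C)(C(C)C)C(C)C)c([Mg]Cl)c1O[Mg]Cl
F3 | step 13 | 8-[(2R)-5-hydroxy-5-methyl-2-(prop-1-en-2-yl)hexyl]-2-[2-methoxy-4-(triisopropylsilyloxy)phenyl]-5,7-bis(triisopropylsilyloxy)-2,3-dihydro-4H-chromen-4-one, both epimers at C2 | C=C(C)[C@H](CCC(C)(C)O)Cc1c(O[Si](C(C)C)(C(C)C)C(C)C)cc(O[Si](C(C)C)(C(C)C)C(C)C)c2c1OC(c1ccc(O[Si](C(C)C)(C(C)C)C(C)C)cc1OC)CC2=O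
F4 | step 13 | (2R,4R)-8-[(2R)-5-hydroxy-5-methyl-2-(prop-1-en-2-yl)hexyl]-2-[2-methoxy-4-(triisopropylsilyloxy)phenyl]-5,7-bis(triisopropylsilyloxy)-3,4-dihydro-2H-chromen-4-ol | C=C(C)[C@H](CCC(C)(C)O)Cc1c(O[Si](C(C)C)(C(C)C)C(C)C)cc(O[Si](C(C)C)(C(C)C)C(C)C)c2c1O[C@@H](c1ccc(O[Si](C(C)C)(C(C)C)C(C)C)cc1OC)C[C@H]2O
F5 | step 6 | lithium 9-methoxy-9-[(2S)-5-methyl-2-(prop-1-en-2-yl)hex-4-en-1-yl]-9-boranuidabicyclo[3.3.1]nonane | [Li+].CO[B-]1(C[C@@H](CC=C(C)C)C(C)=C)C2CCCC1CCC2
F6 | step 6 | 2-[(2R)-5-methyl-2-(prop-1-en-2-yl)hex-4-en-1-yl]-3,5-bis(triisopropylsilyloxy)phenol | C=C(C)[C@H](CC=C(C)C)Cc1c(O)cc(O[Si](C(C)C)(C(C)C)C(C)C)cc1O[Si](C(C)C)(C(C)C)C(C)C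
F7 | step 9 | 2,6-diiodo-3,5-bis(triisopropylsilyloxy)phenol | Oc1c(I)c(O[Si](C(C)C)(C(C)C)C(C)C)cc(O[Si](C(C)C)(C(C)C)C(C)C)c1I
F8 | step 9 | 2,6-diiodo-3,5-bis(triisopropylsilyloxy)phenyl acetate | CC(=O)Oc1c(I)c(O[Si](C(C)C)(C(C)C)C(C)C)cc(O[Si](C(C)C)(C(C)C)C(C)C)c1I
F9 | step 9 | 2-iodo-6-[(2R)-5-methyl-2-(prop-1-en-2-yl)hex-4-en-1-yl]-3,5-bis(triisopropylsilyloxy)phenyl acetate | C=C(C)[C@H](CC=C(C)C)Cc1c(O[Si](C(C)C)(C(C)C)C(C)C)cc(O[Si](C(C)C)(C(C)C)C(C)C)c(I)c1OC(C)=O
F10 | step 9 | 2-[(2S)-3-(3,3-dimethyloxiran-2-yl)-2-(prop-1-en-2-yl)propyl]-6-iodo-3,5-bis(triisopropylsilyloxy)phenyl acetate, both epimers at the oxirane CH | C=C(C)[C@H](CC1OC1(C)C)Cc1c(O[Si](C(C)C)(C(C)C)C(C)C)cc(O[Si](C(C)C)(C(C)C)C(C)C)c(I)c1OC(C)=O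
F11 | step 4 | 2-iodobenzene-1,3,5-triol | Oc1cc(O)c(I)c(O)c1
F12 | step 1 | (4S)-4-benzyl-3-(3-methylbut-2-enoyl)-1,3-oxazolidin-2-one | CC(C)=CC(=O)N1[C@@H](Cc2ccccc2)COC1=O
F13 | step 1 | (4S)-4-benzyl-3-[(2S)-5-methyl-2-(prop-1-en-2-yl)hex-4-enoyl]-1,3-oxazolidin-2-one | C=C(C)[C@H](CC=C(C)C)C(=O)N1[C@@H](Cc2ccccc2)COC1=O
A1 | alternative 1 | target as its 4'-O-tert-butyldimethylsilyl, tertiary O-triethylsilyl ether | C=C(C)[C@H](CCC(C)(C)O[Si](CC)(CC)CC)Cc1c(O)cc(O)c2c1O[C@H](c1ccc(O[Si](C)(C)C(C)(C)C)cc1OC)CC2=O
A2 | alternative 1 | 6-{(3R)-1-[(2S)-2-(4-tert-butyldimethylsilyloxy-2-methoxyphenyl)-4-oxo-3,4-dihydro-2H-pyran-6-yl]-6-methyl-3-(prop-1-en-2-yl)-6-(triethylsilyloxy)heptyl}-2,2-dimethyl-4H-1,3-dioxin-4-one, either epimer at the carbon that becomes C8 | C=C(C)[C@H](CCC(C)(C)O[Si](CC)(CC)CC)CC(C1=CC(=O)OC(C)(C)O1)C1=CC(=O)C[C@@H](c2ccc(O[Si](C)(C)C(C)(C)C)cc2OC)O1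
A3 | alternative 2 | 2-[(2R)-5-methyl-2-(prop-1-en-2-yl)-5-(triethylsilyloxy)hexyl]-5-(4-methoxybenzyloxy)-3-(triisopropylsilyloxy)phenol | C=C(C)[C@H](CCC(C)(C)O[Si](CC)(CC)CC)Cc1c(O)cc(OCc2ccc(OC)cc2)cc1O[Si](C(C)C)(C(C)C)C(C)C
A4 | alternative 2 | triisopropyl{[(4R)-7-methyl-4-(prop-1-en-2-yl)-7-(triethylsilyloxy)oct-1-yn-1-yl]oxy}silane | C=C(C)[C@H](CCC(C)(C)O[Si](CC)(CC)CC)CC#CO[Si](C(C)C)(C(C)C)C(C)C
A5 | alternative 2 | 3-(4-methoxybenzyloxy)cyclobut-2-en-1-one | O=C1C=C(OCc2ccc(OC)cc2)C1
A6 | alternative 3 | (2S,4S)-7-(tert-butyldimethylsilyloxy)-2-(4-hydroxy-2-methoxyphenyl)-4-methoxy-8-[(2R)-5-methyl-2-(prop-1-en-2-yl)-5-(triethylsilyloxy)hexyl]-5-(triisopropylsilyloxy)chromane | C=C(C)[C@H](CCC(C)(C)O[Si](CC)(CC)CC)Cc1c(O[Si](C)(C)C(C)(C)C)cc(O[Si](C(C)C)(C(C)C)C(C)C)c2c1O[C@H](c1ccc(O)cc1OC)C[C@@H]2OC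
A7 | alternative 3 | 3-(tert-butyldimethylsilyloxy)-6-(dimethoxymethyl)-2-[(2R)-5-methyl-2-(prop-1-en-2-yl)-5-(triethylsilyloxy)hexyl]-5-(triisopropylsilyloxy)phenol | C=C(C)[C@H](CCC(C)(C)O[Si](CC)(CC)CC)Cc1c(O[Si](C)(C)C(C)(C)C)cc(O[Si](C(C)C)(C(C)C)C(C)C)c(C(OC)OC)c1O
A8 | alternative 3 | 4-ethenyl-3-methoxyphenol | C=Cc1ccc(O)cc1OC
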